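The vessel, stirred and isothermal, held X while E ran in at a steady rate. E and X gave D.

| flask | E | X | remark | time |
|---|---|---|---|---|
| Thursday's | 0.40 M (fed, over 6.0 min) | 0.43 M | run made earlier |  |
| Wednesday's | 0.40 M (fed, over 6.0 min) | 0.69 M | run made earlier |  |
| dawn | 0.40 M (fed, over 6.0 min) | 0.520 M |  | 6.0 min |
| noon | 0.40 M (fed, over 6.0 min) | 1.00 M |  | 6.0 min |

| run | time / min | E / % | D / % |
|---|---|---|---|
| Thursday's | 0.833 | 14.0 | 1.1 |
| Thursday's | 1.50 | 22.0 | 0.1 |
| Thursday's | 2.50 | 37.5 | 4.7 |
| Thursday's | 3.00 | 43.1 | 5.2 |
| Thursday's | 4.00 | 55.1 | 10.7 |
| Wednesday's | 0.833 | 13.9 | 0 |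
| Wednesday's | 1.50 | 25.2 | 3.7 |
| Wednesday's | 2.50 | 37.2 | 7.0 |
| Wednesday's | 3.00 | 39.8 | 9.8 |
| Wednesday's | 4.00 | 51.5 | 13.7 |

(readings scatter by 1 percentage point)

- part of the E that has reacted at the end, dawn
- part of the E that has reacted at the end, noon
- what raising the concentration of X from its lowest to its highest value here does to the part of the E that has reacted (changes below 5 percentage points count as none) (no change / it rises / it falls)

- percentages count the whole charge, also what has not yet gone in

1. I took the E present as the large thing and D as the small correction. Up to 4.00 min, E had climbed nearly straight in both runs, so the area under its curve was about a triangle.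

2. Dividing D at 4.00 min by that area and by c_X gave a pseudo-first-order constant per unit of X. The mean of the two runs was 0.209 /M/min, a reading with their scatter.

3. Let x be this constant times c_X times the dosing time. Under steady feed, with E lost first-order at a fixed c_X, the reacted share at the end of the feed is one minus (one minus e^−x)/x. With c_X as charged, that gave 26.6 % at dawn and 43.1 % at noon.

4. The weak link was c_X, held at its charge. I assumed one X lost per D and used the mean c_X over each run. The runs then gave the working constant, the mean-X rate constant 0.219 /M/min.

5. Taking c_X 0.467 M at dawn and 0.914 M at noon, I committed to 25.3 % and 41.8 %.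

The forecast, made separately, said 26 % (23 % to 29 %) at dawn and 34 % (29 % to 42 %) at noon, and that it rises. It read that “the apparent order in X is about 0.5”, so its noon figure stood lower than mine.

The flasks gave 22.3 % at dawn and 37.7 % at noon. As for the part of the E reacted, on raising X from dawn's charge to noon's, it rises, by 15 percentage points.

E + X → Z + D (k = 0.210 /M/min); X + Z ⇌ L, settled at all times (K = 180 /M) At the end of dawn, 66.0 % of the X stood free. With c_X as the mean of charge and that end value, the carried 0.219 /M/min reckons dawn at 23.7 %. The neighbour charged with 0.60 M of X kept 67 % free, which reckons to 26.7 %. That flask gave 25.2 %.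

Readings and results were computed with constants of no real substance.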